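A bend in a first-order plot tempts you to say the catalyst is dying. Friday's run has such a bend: the apparent constant is 0.0118 s⁻¹ up to 20.0 s, but 0.00842 s⁻¹ up to 80.0 s.

in all of them: substrate 10 mM
- Friday's: acid 0.30 mM; scavenger 1 equiv; the very flask that is asked about, followed so far
- flask: acid 0.300 mM; scavenger 1.00 equiv; time 3.0 min

- Friday's (time / s: substrate / %, product / %): 10.0: 89, 9; 20.0: 79, 14; 40.0: 70, 28; 80.0: 51, 44

(standard deviation of a reading: 2 percentage points)

- acid is the free proton; pH is minus the decimal logarithm of its molar concentration

1. part of the substrate that has reacted at 3.0 min
2. pH of the solution at 3.0 min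

Climb the time scales of this flask, fastest first. Averaged over Friday's readings, 4 percentage points of the substrate charged stands in neither column, against a scatter of 2 points on a single reading, so I read a small, quick holding-back of substrate, which can bend the early plot.

Next comes turnover. By 80.0 s the product is 14.7 times the acid charged, so the acid comes back after each turn. Read slice by slice, the constant is 0.00605 s⁻¹ from 20.0 s to 40.0 s and 0.00792 s⁻¹ from 40.0 s to 80.0 s, so these readings show no further fall, and I treat the decay as pseudo-first-order at constant c(acid).

Define the acid-scaled constant as the substrate's first-order constant divided by c(acid), 28.1 L mol⁻¹ s⁻¹, read at the last point, where the early holding-back weighs least. At the start the substrate falls at this constant times c(acid), late it tends to zero, and an exponential joins both ends. The mean life is 119 s, so my reckoning gives 78.0% reacted at 3.0 min, with the pH of the charged acid, 3.52.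

The forecast differs, with 70% (62% to 80%) and pH 3.95 (3.55 to 4.35), reading the run as “the scavenger slowly consuming the acid”.

The flask gives 76.9% at pH 3.52.

    weak acid ⇌ conjugate base + acid, settled at all times (K = 6.30 × 10⁻⁷ M)
    substrate → weak acid + product (k = 1.60 × 10⁻⁴ s⁻¹)
    weak acid + scavenger → scavenged by-product (k = 48.1 L mol⁻¹ s⁻¹)
    substrate + acid → weak acid + acid + product (k = 27.1 L mol⁻¹ s⁻¹)
    substrate + weak acid ⇌ idle adduct, settled at all times (K = 458 L mol⁻¹)

At 3.00 min the flask's acid stands at 100% of charge, with 28% of the scavenger left. For the neighbour flask, the same but charged with 0.12 mM of acid, the acid-scaled constant gives 45.5% reacted at 3.0 min, and that neighbour flask reaches 46.7%.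

The runs are simulated on assumed constants; the scatter is artificial.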